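The carotenoid (carotenoid numbering) is cut at C11=C12 into a C25 ylide carrying the ε-ring and a C15 keto-enal (C1–C11 with the C19 ester) in which a 2,3-disubstituted furan masks the C8 ketone and C11 aldehyde. Everything rests on the hydroxylated cyclohexene ring C1–C6: it is made from (S)-4-silyloxy-2,2-dimethylcyclopentanone by Lewis-acid-catalysed diazoethane homologation, which inserts C5 with its methyl between the carbonyl carbon C6 and C4 in one operation. The step exploits the quaternary C1(CH3)2 next to C6: it leaves C4 as the only migrating carbon and C5 as the only enolisable site, so the derived C5=C6 enol triflate is regiodefined for coupling to the furan.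

Key step: step 4

Remark: ring C1–C6 carries the 3-OH, C19 is the CH2O carbon on C9, primed numbers belong to the ε-ring half; (R)-α-ionone of high ee is assumed to be purchasable, and diazoethane is generated from commercial N-ethyl-N-nitrosourea just before use.

Step 1
Reactants: 1 2,2-dimethylcyclopentan-1-one
Product: 2 5,5-dimethylcyclopent-2-en-1-one
Conditions: IBX (1.5 equiv), 4-methoxypyridine N-oxide, DMSO, 25 °C
Reagents that add atoms: none
Why: IBX dehydrogenation of a ketone to its enone (Nicolaou) can only run through the enol on the CH2 side because the other α-carbon is quaternary.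

Step 2
Reactants: 2 5,5-dimethylcyclopent-2-en-1-one
Product: 4 (S)-4-hydroxy-2,2-dimethylcyclopentan-1-one, via β-boryl ketone 3 (not isolated)
Conditions: CuCl (3 mol %), NaOt-Bu (5 mol %), Josiphos-type bisphosphine (3 mol %), B2pin2, MeOH (2 equiv), THF, 25 °C; then NaBO3·4H2O, THF/H2O, 25 °C
Reagents that add atoms: sodium perborate, [Na+].[O-]OB=O (hydroxyl O of 4); bis(pinacolato)diboron, CC1(C)OB(OC1(C)C)B1OC(C)(C)C(C)(C)O1 (boron of 3 only)
Why: Copper-catalysed asymmetric conjugate borylation sets the future C3 under ligand control (the ligand enantiomer that delivers the S boronate is used), and perborate oxidation of the C–B bond proceeds with retention.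

Step 3
Reactants: 4 (S)-4-hydroxy-2,2-dimethylcyclopentan-1-one
Product: 5 (S)-4-[(tert-butyldimethylsilyl)oxy]-2,2-dimethylcyclopentan-1-one
Conditions: TBSCl, imidazole, DMF, 0 → 25 °C
Reagents that add atoms: tert-butyldimethylsilyl chloride, CC(C)(C)[Si](C)(C)Cl
Why: Standard silylation protects the future 3-OH against the Lewis acid, base and organometallic reagents of steps 4–8.

Step 4
Reactants: 5 (S)-4-[(tert-butyldimethylsilyl)oxy]-2,2-dimethylcyclopentan-1-one; 6 N-ethyl-N-nitrosourea
Product: 8 (4R)-4-[(tert-butyldimethylsilyl)oxy]-2,2,6-trimethylcyclohexan-1-one (both C6 epimers), via diazoethane 7 (not isolated)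
Conditions: 7 from 6 (aq. KOH/Et2O, 0 °C, ether layer dried over KOH); Sc(OTf)3 (10 mol %), toluene/CH2Cl2, −78 → −30 °C
Reagents that add atoms: diazoethane (7, made from 6), CC=[N+]=[N-]
Why: The Sc(III)-activated carbonyl carbon C6 of 5 is attacked by the nucleophilic carbon of diazoethane to give a β-alkoxy diazonium betaine, and the ring CH2 (C4) anti to N2 shifts with loss of N2, inserting CH(CH3) (C5 with C18) between C6 and C4. The closest known reaction type is the Lewis-acid-catalysed diazoalkane homologation of cycloalkanones (Tiffeneau–Demjanov-type ring expansion). No ring is closed by cyclisation: the existing five-membered ring is enlarged to the six-membered ketone by a 1,2-carbon shift. The silyloxy centre (future C3) is a bystander and is carried through unchanged (S in 5, R in 8), while the new methyl-bearing centre C5 forms as a mixture that does not matter because C5 becomes sp2 in step 5. The step needs migration of the methylene and not of the quaternary carbon, and the C1 gem-dimethyl group secures this by disfavouring shift of the fully substituted carbon and by shielding the hindered product ketone from a second homologation.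

Step 5
Reactants: 8 (4R)-4-[(tert-butyldimethylsilyl)oxy]-2,2,6-trimethylcyclohexan-1-one
Product: 10 (R)-4-[(tert-butyldimethylsilyl)oxy]-2,6,6-trimethylcyclohex-1-en-1-yl trifluoromethanesulfonate, via potassium enolate 9 (not isolated)
Conditions: KHMDS (1.2 equiv), THF, −78 → 0 °C; then PhNTf2, −78 → 25 °C
Reagents that add atoms: N-phenylbis(trifluoromethanesulfonimide), O=S(=O)(N(c1ccccc1)S(=O)(=O)C(F)(F)F)C(F)(F)F
Why: Deprotonation is possible only at the methine C5 because C1 is quaternary, so O-triflation of the single enolate fixes the C5=C6 double bond and erases the C5 stereocentre.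

Step 6
Reactants: 11 methyl 2-methylfuran-3-carboxylate
Product: 12 methyl 2-(bromomethyl)furan-3-carboxylate
Conditions: NBS (1.05 equiv), AIBN (5 mol %), PhCF3, 80 °C
Reagents that add atoms: N-bromosuccinimide, O=C1CCC(=O)N1Br
Why: Wohl–Ziegler radical bromination should take the furfurylic methyl group (future C7), the ester deactivating the ring toward electrophilic bromination.

Step 7
Reactants: 12 methyl 2-(bromomethyl)furan-3-carboxylate; 10 (R)-4-[(tert-butyldimethylsilyl)oxy]-2,6,6-trimethylcyclohex-1-en-1-yl trifluoromethanesulfonate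
Product: 14 methyl 2-{[(R)-4-[(tert-butyldimethylsilyl)oxy]-2,6,6-trimethylcyclohex-1-en-1-yl]methyl}furan-3-carboxylate, via furfurylzinc bromide 13 (not isolated)
Conditions: activated Zn dust, LiCl, THF, 0 → 25 °C; then 10, Pd(OAc)2 (3 mol %), SPhos (6 mol %), THF/NMP, 50 °C
Reagents that add atoms: none
Why: Negishi sp3–sp2 cross-coupling of a benzylic-type zinc reagent with the alkenyl triflate forms the C6–C7 bond and tolerates ester and silyl ether; the bulky biarylphosphine is chosen for the hindered tetrasubstituted triflate.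

Step 8
Reactants: 14 methyl 2-{[(R)-4-[(tert-butyldimethylsilyl)oxy]-2,6,6-trimethylcyclohex-1-en-1-yl]methyl}furan-3-carboxylate
Product: 15 (2-{[(R)-4-[(tert-butyldimethylsilyl)oxy]-2,6,6-trimethylcyclohex-1-en-1-yl]methyl}furan-3-yl)methanol
Conditions: DIBAL-H (2.3 equiv), CH2Cl2, −78 → 0 °C; Rochelle salt work-up
Reagents that add atoms: none
Why: Hydride reduction of the ester gives the primary alcohol (future C19 carbinol) and leaves furan, alkene and silyl ether intact.

Step 9
Reactants: 15 (2-{[(R)-4-[(tert-butyldimethylsilyl)oxy]-2,6,6-trimethylcyclohex-1-en-1-yl]methyl}furan-3-yl)methanol; 16 (E)-oct-2-enoic acid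
Product: 17 (2-{[(R)-4-[(tert-butyldimethylsilyl)oxy]-2,6,6-trimethylcyclohex-1-en-1-yl]methyl}furan-3-yl)methyl (E)-oct-2-enoate
Conditions: EDC·HCl (1.3 equiv), DMAP (0.1 equiv), CH2Cl2, 0 → 25 °C
Reagents that add atoms: none
Why: Steglich-type carbodiimide esterification should acylate the primary alcohol without isomerising the conjugated double bond of the acid.

Step 10
Reactants: 17 (2-{[(R)-4-[(tert-butyldimethylsilyl)oxy]-2,6,6-trimethylcyclohex-1-en-1-yl]methyl}furan-3-yl)methyl (E)-oct-2-enoate
Product: 18 (2-{[(R)-4-hydroxy-2,6,6-trimethylcyclohex-1-en-1-yl]methyl}furan-3-yl)methyl (E)-oct-2-enoate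
Conditions: TBAF (1.5 equiv), AcOH (1.5 equiv), THF, 25 °C
Reagents that add atoms: none
Why: Buffered fluoride desilylation frees the 3-OH while the enoate ester and the furan are untouched.

Step 11
Reactants: 18 (2-{[(R)-4-hydroxy-2,6,6-trimethylcyclohex-1-en-1-yl]methyl}furan-3-yl)methyl (E)-oct-2-enoate
Product: 20 [(E)-2-{2-[(R)-4-hydroxy-2,6,6-trimethylcyclohex-1-en-1-yl]acetyl}-4-oxobut-2-en-1-yl] (E)-oct-2-enoate, via Z keto-enal 19 (not isolated)
Conditions: NBS (1.05 equiv), NaHCO3, acetone/H2O (10:1), −20 °C; extractive work-up; then I2 (2 mol %), CH2Cl2, 25 °C, diffuse light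
Reagents that add atoms: water, O
Why: Oxidative furan ring opening (bromonium attack at the free furan α-CH, hydration at the substituted α-carbon, collapse of the 2,5-dihydrofuran) unveils the C8 ketone and C11 aldehyde; the electron-rich furan should react far faster than the hindered tetrasubstituted C5=C6 bond, and iodine-catalysed isomerisation of the first-formed cis enedione should give the more stable 9E isomer.

Step 12
Reactants: 21 (R)-α-ionone
Product: 22 (3R,6R)-3-hydroxy-α-ionone
Conditions: cytochrome P450 monooxygenase (engineered P450 BM3 variant, cell-free extract), NADP+ (cat.), alcohol dehydrogenase/2-propanol recycling, air, phosphate buffer pH 7.5, 2 % DMSO, 25 °C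
Reagents that add atoms: dioxygen, O=O
Why: Enzymatic allylic C–H hydroxylation by a cytochrome P450 monooxygenase, known for α-ionone, takes place at C3' on the ring face opposite the C6' side chain, so the 6'R substrate should give the trans (3'R,6'R) alcohol.

Step 13
Reactants: 22 (3R,6R)-3-hydroxy-α-ionone; 23 vinylmagnesium bromide
Product: 24 (E)-1-[(1R,4R)-4-hydroxy-2,6,6-trimethylcyclohex-2-en-1-yl]-3-methylpenta-1,4-dien-3-ol (both carbinol epimers)
Conditions: vinylmagnesium bromide (3 equiv), THF, −20 → 0 °C; aq. NH4Cl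
Reagents that add atoms: vinylmagnesium bromide (23), C=C[Mg]Br
Why: Grignard 1,2-addition to the enone carbonyl (one equivalent is spent on the hydroxyl) gives the tertiary bis-allylic carbinol, whose configuration is lost on ionisation in step 14.

Step 14
Reactants: 24 (E)-1-[(1R,4R)-4-hydroxy-2,6,6-trimethylcyclohex-2-en-1-yl]-3-methylpenta-1,4-dien-3-ol; 25 triphenylphosphine hydrobromide
Product: 26 [(2E,4E)-5-[(1R,4R)-4-hydroxy-2,6,6-trimethylcyclohex-2-en-1-yl]-3-methylpenta-2,4-dien-1-yl]triphenylphosphonium bromide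
Conditions: Ph3P·HBr (1.05 equiv), MeOH/CH2Cl2, 0 → 25 °C
Reagents that add atoms: triphenylphosphine hydrobromide (25), [Br-].[PH+](c1ccccc1)(c1ccccc1)c1ccccc1
Why: Ionisation of the tertiary bis-allylic alcohol gives a pentadienyl cation that triphenylphosphine captures at the unhindered terminus (SN1' allylic transposition), while the less readily ionised secondary ring alcohol should survive at low temperature.

Step 15
Reactants: 26 [(2E,4E)-5-[(1R,4R)-4-hydroxy-2,6,6-trimethylcyclohex-2-en-1-yl]-3-methylpenta-2,4-dien-1-yl]triphenylphosphonium bromide; 27 (2E,4E,6E)-2,7-dimethylocta-2,4,6-trienedial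
Product: 28 (2E,4E,6E,8E,10E,12E)-13-[(1R,4R)-4-hydroxy-2,6,6-trimethylcyclohex-2-en-1-yl]-2,7,11-trimethyltrideca-2,4,6,8,10,12-hexaenal
Conditions: 27 (2 equiv), NaOMe (1.1 equiv), MeOH/CH2Cl2, 0 → 25 °C; then heptane, 80 °C (E/Z equilibration), crystallisation
Reagents that add atoms: none
Why: Wittig olefination of one formyl group of the symmetrical dialdehyde (used in excess to suppress double reaction) forms C11'=C12', and thermal equilibration should converge the new double bond to E.

Step 16
Reactants: 28 (2E,4E,6E,8E,10E,12E)-13-[(1R,4R)-4-hydroxy-2,6,6-trimethylcyclohex-2-en-1-yl]-2,7,11-trimethyltrideca-2,4,6,8,10,12-hexaenal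
Product: 29 (2E,4E,6E,8E,10E,12E)-13-[(1R,4R)-4-hydroxy-2,6,6-trimethylcyclohex-2-en-1-yl]-2,7,11-trimethyltrideca-2,4,6,8,10,12-hexaen-1-ol
Conditions: NaBH4, EtOH/THF, 0 °C
Reagents that add atoms: none
Why: Borohydride 1,2-reduction of the polyenal gives the primary allylic alcohol.

Step 17
Reactants: 29 (2E,4E,6E,8E,10E,12E)-13-[(1R,4R)-4-hydroxy-2,6,6-trimethylcyclohex-2-en-1-yl]-2,7,11-trimethyltrideca-2,4,6,8,10,12-hexaen-1-ol; 25 triphenylphosphine hydrobromide
Product: 30 [(2E,4E,6E,8E,10E,12E)-13-[(1R,4R)-4-hydroxy-2,6,6-trimethylcyclohex-2-en-1-yl]-2,7,11-trimethyltrideca-2,4,6,8,10,12-hexaen-1-yl]triphenylphosphonium bromide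
Conditions: Ph3P·HBr (1.05 equiv), MeOH/CH2Cl2, 25 °C, dark
Reagents that add atoms: triphenylphosphine hydrobromide (25), [Br-].[PH+](c1ccccc1)(c1ccccc1)c1ccccc1
Why: SN1-type substitution of the polyenylic primary alcohol through its delocalised cation gives the C25 phosphonium salt.

Step 18
Reactants: 30 [(2E,4E,6E,8E,10E,12E)-13-[(1R,4R)-4-hydroxy-2,6,6-trimethylcyclohex-2-en-1-yl]-2,7,11-trimethyltrideca-2,4,6,8,10,12-hexaen-1-yl]triphenylphosphonium bromide; 20 [(E)-2-{2-[(R)-4-hydroxy-2,6,6-trimethylcyclohex-1-en-1-yl]acetyl}-4-oxobut-2-en-1-yl] (E)-oct-2-enoate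
Product: 31 (3R,3'R,6'R)-3,3'-dihydroxy-8-oxo-7,8-dihydro-β,ε-caroten-19-yl (E)-oct-2-enoate (target)
Conditions: 1,2-epoxybutane (excess), 2-propanol/CH2Cl2, 45 °C, dark, argon; then EtOAc/heptane, 70 °C (E/Z equilibration), chromatography, crystallisation
Reagents that add atoms: none
Why: Wittig olefination under base-free epoxide conditions joins C12 to the aldehyde C11, the most electrophilic site of 20, without a strong base that could enolise C7 or displace the allylic octenoate, and thermal equilibration should give the all-E polyene.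

Compound list
1 | 2,2-dimethylcyclopentan-1-one | CC1(C)CCCC1=O | starting material
2 | 5,5-dimethylcyclopent-2-en-1-one | CC1(C)CC=CC1=O | intermediate
3 | (S)-2,2-dimethyl-4-(4,4,5,5-tetramethyl-1,3,2-dioxaborolan-2-yl)cyclopentan-1-one | O=C1C[C@@H](B2OC(C)(C)C(C)(C)O2)CC1(C)C | intermediate (not isolated)
4 | (S)-4-hydroxy-2,2-dimethylcyclopentan-1-one | O=C1C[C@@H](O)CC1(C)C | intermediate
5 | (S)-4-[(tert-butyldimethylsilyl)oxy]-2,2-dimethylcyclopentan-1-one | O=C1C[C@@H](O[Si](C)(C)C(C)(C)C)CC1(C)C | intermediate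
6 | N-ethyl-N-nitrosourea | CCN(N=O)C(N)=O | starting material
7 | diazoethane | CC=[N+]=[N-] | intermediate (not isolated)
8 | (4R)-4-[(tert-butyldimethylsilyl)oxy]-2,2,6-trimethylcyclohexan-1-one (C6 epimers) | CC1C[C@@H](O[Si](C)(C)C(C)(C)C)CC(C)(C)C1=O | intermediate
9 | potassium (R)-4-[(tert-butyldimethylsilyl)oxy]-2,6,6-trimethylcyclohex-1-en-1-olate | [K+].[O-]C1=C(C)C[C@@H](O[Si](C)(C)C(C)(C)C)CC1(C)C | intermediate (not isolated)
10 | (R)-4-[(tert-butyldimethylsilyl)oxy]-2,6,6-trimethylcyclohex-1-en-1-yl trifluoromethanesulfonate | O=S(=O)(OC1=C(C)C[C@@H](O[Si](C)(C)C(C)(C)C)CC1(C)C)C(F)(F)F | intermediate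
11 | methyl 2-methylfuran-3-carboxylate | COC(=O)c1ccoc1C | starting material
12 | methyl 2-(bromomethyl)furan-3-carboxylate | COC(=O)c1ccoc1CBr | intermediate
13 | {[3-(methoxycarbonyl)furan-2-yl]methyl}zinc bromide | COC(=O)c1ccoc1C[Zn]Br | intermediate (not isolated)
14 | methyl 2-{[(R)-4-[(tert-butyldimethylsilyl)oxy]-2,6,6-trimethylcyclohex-1-en-1-yl]methyl}furan-3-carboxylate | COC(=O)c1ccoc1CC1=C(C)C[C@@H](O[Si](C)(C)C(C)(C)C)CC1(C)C | intermediate
15 | (2-{[(R)-4-[(tert-butyldimethylsilyl)oxy]-2,6,6-trimethylcyclohex-1-en-1-yl]methyl}furan-3-yl)methanol | OCc1ccoc1CC1=C(C)C[C@@H](O[Si](C)(C)C(C)(C)C)CC1(C)C | intermediate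
16 | (E)-oct-2-enoic acid | CCCCC/C=C/C(=O)O | starting material
17 | (2-{[(R)-4-[(tert-butyldimethylsilyl)oxy]-2,6,6-trimethylcyclohex-1-en-1-yl]methyl}furan-3-yl)methyl (E)-oct-2-enoate | CCCCC/C=C/C(=O)OCc1ccoc1CC1=C(C)C[C@@H](O[Si](C)(C)C(C)(C)C)CC1(C)C | intermediate
18 | (2-{[(R)-4-hydroxy-2,6,6-trimethylcyclohex-1-en-1-yl]methyl}furan-3-yl)methyl (E)-oct-2-enoate | CCCCC/C=C/C(=O)OCc1ccoc1CC1=C(C)C[C@@H](O)CC1(C)C | intermediate
19 | [(Z)-2-{2-[(R)-4-hydroxy-2,6,6-trimethylcyclohex-1-en-1-yl]acetyl}-4-oxobut-2-en-1-yl] (E)-oct-2-enoate | CCCCC/C=C/C(=O)OC/C(=C/C=O)C(=O)CC1=C(C)C[C@@H](O)CC1(C)C | intermediate (not isolated)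
20 | [(E)-2-{2-[(R)-4-hydroxy-2,6,6-trimethylcyclohex-1-en-1-yl]acetyl}-4-oxobut-2-en-1-yl] (E)-oct-2-enoate | CCCCC/C=C/C(=O)OC/C(=C\C=O)C(=O)CC1=C(C)C[C@@H](O)CC1(C)C | intermediate
21 | (R)-α-ionone, (E)-4-[(1R)-2,6,6-trimethylcyclohex-2-en-1-yl]but-3-en-2-one | CC(=O)/C=C/[C@H]1C(C)=CCCC1(C)C | starting material
22 | (3R,6R)-3-hydroxy-α-ionone, (E)-4-[(1R,4R)-4-hydroxy-2,6,6-trimethylcyclohex-2-en-1-yl]but-3-en-2-one | CC(=O)/C=C/[C@H]1C(C)=C[C@H](O)CC1(C)C | intermediate
23 | vinylmagnesium bromide | C=C[Mg]Br | starting material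
24 | (E)-1-[(1R,4R)-4-hydroxy-2,6,6-trimethylcyclohex-2-en-1-yl]-3-methylpenta-1,4-dien-3-ol (carbinol epimers) | C=CC(C)(O)/C=C/[C@H]1C(C)=C[C@H](O)CC1(C)C | intermediate
25 | triphenylphosphine hydrobromide | [Br-].[PH+](c1ccccc1)(c1ccccc1)c1ccccc1 | starting material
26 | [(2E,4E)-5-[(1R,4R)-4-hydroxy-2,6,6-trimethylcyclohex-2-en-1-yl]-3-methylpenta-2,4-dien-1-yl]triphenylphosphonium bromide | c1ccccc1[P+](c1ccccc1)(c1ccccc1)C/C=C(C)/C=C/[C@H]1C(C)=C[C@H](O)CC1(C)C.[Br-] | intermediate
27 | (2E,4E,6E)-2,7-dimethylocta-2,4,6-trienedial | O=C/C(C)=C/C=C/C=C(C)/C=O | starting material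
28 | (2E,4E,6E,8E,10E,12E)-13-[(1R,4R)-4-hydroxy-2,6,6-trimethylcyclohex-2-en-1-yl]-2,7,11-trimethyltrideca-2,4,6,8,10,12-hexaenal | O=C/C(C)=C/C=C/C=C(C)/C=C/C=C(C)/C=C/[C@H]1C(C)=C[C@H](O)CC1(C)C | intermediate
29 | (2E,4E,6E,8E,10E,12E)-13-[(1R,4R)-4-hydroxy-2,6,6-trimethylcyclohex-2-en-1-yl]-2,7,11-trimethyltrideca-2,4,6,8,10,12-hexaen-1-ol | OC/C(C)=C/C=C/C=C(C)/C=C/C=C(C)/C=C/[C@H]1C(C)=C[C@H](O)CC1(C)C | intermediate
30 | [(2E,4E,6E,8E,10E,12E)-13-[(1R,4R)-4-hydroxy-2,6,6-trimethylcyclohex-2-en-1-yl]-2,7,11-trimethyltrideca-2,4,6,8,10,12-hexaen-1-yl]triphenylphosphonium bromide | c1ccccc1[P+](c1ccccc1)(c1ccccc1)C/C(C)=C/C=C/C=C(C)/C=C/C=C(C)/C=C/[C@H]1C(C)=C[C@H](O)CC1(C)C.[Br-] | intermediate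
31 | (3R,3'R,6'R)-3,3'-dihydroxy-8-oxo-7,8-dihydro-β,ε-caroten-19-yl (E)-oct-2-enoate | CCCCC/C=C/C(=O)OC\C(=C/C=C/C(C)=C/C=C/C=C(C)/C=C/C=C(C)/C=C/[C@H]1C(C)=C[C@H](O)CC1(C)C)C(=O)CC1=C(C)C[C@@H](O)CC1(C)C | target

Total step count: 18. Longest linear sequence: 11 steps (steps 1–5, 7–11 and 18).

Steps most likely to fail

Step 4. Addition of the secondary diazoalkane to the neopentyl-type carbonyl may be slow, so that Lewis-acid decomposition of diazoethane, β-elimination of the silyloxy group or incomplete control of which carbon migrates erodes the homologation. The fallback sets out from 5 and returns at 8. Ketone 5 is homologated with trimethylsilyldiazomethane and Me3Al (CH2Cl2, −78 °C), a stabilised diazo nucleophile that tolerates hindrance, to give the C-silyl ketone F1. Brief treatment with 1 M HCl in THF removes the silyl group and gives the demethyl ketone F2. LDA then MeI (THF, −78 °C) methylates C5 through the only possible enolate and gives 8. The ring is still enlarged from five to six members, but C18 is introduced separately.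

Step 11. Bromonium formation at the C5=C6 bond may compete with attack on the furan, and the labile keto-enal may be lost during unveiling and isolation. The fallback sets out from 18 and returns at 19. Anodic methoxylation of 18 (MeOH, Et4NOTs, graphite anode, controlled potential, −20 °C) oxidises only the more easily oxidised furan and gives the storable dimethoxydihydrofuran F3. Buffered hydrolysis (aq. AcOH/THF, 0 °C) immediately before use releases 19, which is isomerised with iodine to 20 as in the route.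

Step 18. The allylic octenoate may be lost by addition–elimination at C10/C19, or C7 may be enolised, while the ylide is present, and the E/Z outcome may be poor. The fallback sets out from 15 and returns at 31, with the ester introduced last. Alcohol 15 is desilylated (TBAF, THF) to the diol F4. NBS/NaHCO3 in aqueous acetone followed by catalytic iodine gives the hydroxymethyl keto-enal F5, which should exist largely as its five-membered lactol. Wittig reaction of F5 with 30 under the epoxybutane conditions gives siphonaxanthin F6, which has no leaving group at C19. A lipase (Candida antarctica lipase B, toluene, molecular sieves) then esterifies the primary allylic 19-OH with acid 16 in preference to the two secondary ring hydroxyls and gives 31.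

Further compounds
F1 | step 4 | (4S)-4-[(tert-butyldimethylsilyl)oxy]-2,2-dimethyl-6-(trimethylsilyl)cyclohexan-1-one | C[Si](C)(C)C1C[C@@H](O[Si](C)(C)C(C)(C)C)CC(C)(C)C1=O
F2 | step 4 | (R)-4-[(tert-butyldimethylsilyl)oxy]-2,2-dimethylcyclohexan-1-one | O=C1CC[C@@H](O[Si](C)(C)C(C)(C)C)CC1(C)C
F3 | step 11 | (2-{[(R)-4-hydroxy-2,6,6-trimethylcyclohex-1-en-1-yl]methyl}-2,5-dimethoxy-2,5-dihydrofuran-3-yl)methyl (E)-oct-2-enoate | CCCCC/C=C/C(=O)OCC1=CC(OC)OC1(OC)CC1=C(C)C[C@@H](O)CC1(C)C
F4 | step 18 | (R)-4-{[3-(hydroxymethyl)furan-2-yl]methyl}-3,5,5-trimethylcyclohex-3-en-1-ol | OCc1ccoc1CC1=C(C)C[C@@H](O)CC1(C)C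
F5 | step 18 | (E)-3-(hydroxymethyl)-5-[(R)-4-hydroxy-2,6,6-trimethylcyclohex-1-en-1-yl]-4-oxopent-2-enal | OC/C(=C\C=O)C(=O)CC1=C(C)C[C@@H](O)CC1(C)C
F6 | step 18 | siphonaxanthin, (3R,3'R,6'R)-3,19,3'-trihydroxy-7,8-dihydro-β,ε-caroten-8-one | OC\C(=C/C=C/C(C)=C/C=C/C=C(C)/C=C/C=C(C)/C=C/[C@H]1C(C)=C[C@H](O)CC1(C)C)C(=O)CC1=C(C)C[C@@H](O)CC1(C)C
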